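## Retrosynthetic overview

1. The last step forms the C6–C7 bond. An alkenyl bromide adds to an epoxy aldehyde under Ni/Cr mediation, and the new C6 alkoxide opens a cis-placed β-lactone. The ten-membered ring and the butenolide therefore form together, and C13–OH is released without a protecting group.
2. The seco-aldehyde comes from a C1–C10 Ni/Cr coupling of an east vinyl iodide with a west aldehyde, followed by selective oxidation of the primary alcohol.
3. The east fragment comes from bromopalladation/carbonylation of a 2-alkyn-1-ol, which fixes the tetrasubstituted C7=C11 geometry. That alkynol comes from asymmetric alkynylation of (Z)-3-iodobut-2-enal and tigloylation.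
4. The west fragment comes from Sharpless epoxidation of geraniol and ozonolysis.
5. Ring order: oxirane, then a temporary oxetan-2-one, then carbocycle and butenolide in one operation.

Atom labels C1–C15 follow germacrane numbering of the target (C1 carbinol, C4–C5 oxirane, C6 lactone oxygen, C8 tiglate).

Assumption: the facial sense of the two ligand-controlled additions (steps 3 and 9) is assigned by analogy. Both ligands are available as either antipode, so the mirror-image ligand is used if the sense is reversed.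

## Route

Step 1
Reactants: 1 but-2-yn-1-ol
Product: 3 (Z)-3-iodobut-2-en-1-ol, via cyclic alkenylalanate 2 (not isolated)
Conditions: NaAlH2(OCH2CH2OMe)2 (1.5 equiv), Et2O, 0 °C to rt; I2, THF, −78 °C
Reagents that add atoms: iodine, II
Why: Hydroxyl-directed trans-hydroalumination places aluminium on C3 in a five-membered chelate, and iodinolysis with retention gives only the Z-iodide, which fixes the later C9=C10 geometry.

Step 2
Reactants: 3 (Z)-3-iodobut-2-en-1-ol
Product: 4 (Z)-3-iodobut-2-enal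
Conditions: MnO2 (15 equiv), CH2Cl2, rt, dark
Reagents that add atoms: none
Why: Neutral MnO2 oxidation of an allylic alcohol leaves the C–I bond and the Z-geometry untouched.

Step 3
Reactants: 4 (Z)-3-iodobut-2-enal; 5 tert-butyldimethyl(prop-2-yn-1-yloxy)silane
Product: 7 (2Z,4S)-7-[(tert-butyldimethylsilyl)oxy]-2-iodohept-2-en-5-yn-4-ol, via alkynylzinc 6 (not isolated)
Conditions: Me2Zn (3 equiv), (R,R)-ProPhenol (20 mol %), Ph3PO (40 mol %), toluene, 4 °C
Reagents that add atoms: none
Why: Dinuclear-zinc ProPhenol asymmetric alkynylation, which works best on enals, delivers the alkynylzinc to one aldehyde face and sets C8 as S.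

Step 4
Reactants: 7 (2Z,4S)-7-[(tert-butyldimethylsilyl)oxy]-2-iodohept-2-en-5-yn-4-ol; 8 tigloyl chloride
Product: 9 (2Z,4S)-7-[(tert-butyldimethylsilyl)oxy]-2-iodohept-2-en-5-yn-4-yl (E)-2-methylbut-2-enoate
Conditions: Et3N, DMAP (10 mol %), CH2Cl2, 0 °C to rt
Reagents that add atoms: none
Why: DMAP-catalysed acylation of the only free hydroxyl installs the tiglate with retention at C8, before any other hydroxyl exists.

Step 5
Reactants: 9 (2Z,4S)-7-[(tert-butyldimethylsilyl)oxy]-2-iodohept-2-en-5-yn-4-yl (E)-2-methylbut-2-enoate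
Product: 10 (2Z,4S)-7-hydroxy-2-iodohept-2-en-5-yn-4-yl (E)-2-methylbut-2-enoate
Conditions: HF·pyridine, THF, 0 °C
Reagents that add atoms: none
Why: Fluoride desilylation frees the propargylic alcohol, and the linear alkyne rules out acyl migration from O8.

Step 6
Reactants: 10 (2Z,4S)-7-hydroxy-2-iodohept-2-en-5-yn-4-yl (E)-2-methylbut-2-enoate
Product: 11 (1Z,2S,3Z)-1-bromo-4-iodo-1-(2-oxooxetan-3-ylidene)pent-3-en-2-yl (E)-2-methylbut-2-enoate
Conditions: PdBr2 (10 mol %), CuBr2 (5 equiv), CO (20 atm), THF, 30 °C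
Reagents that add atoms: carbon monoxide, [C-]#[O+]; copper dibromide, [Cu+2].[Br-].[Br-]
Why: In this oxidative cyclocarbonylation of a 2-alkyn-1-ol, hydroxyl-directed cis-bromopalladation, CO insertion and lactonisation place Br on C7 cis to the new C12 carbonyl (Z), while excess CuBr2 keeps palladium divalent so that the C–I bond is spared.

Step 7
Reactants: 12 geraniol
Product: 13 (2R,3R)-2,3-epoxygeraniol
Conditions: Ti(OiPr)4 (5 mol %), D-(−)-diethyl tartrate (7 mol %), t-BuOOH, 4 Å MS, CH2Cl2, −20 °C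
Reagents that add atoms: tert-butyl hydroperoxide, CC(C)(C)OO
Why: Sharpless asymmetric epoxidation with the D-tartrate epoxidises only the allylic alcohol alkene and sets C4 (R) and C5 (R) as the trans-oxirane.

Step 8
Reactants: 13 (2R,3R)-2,3-epoxygeraniol
Product: 15 3-[(2R,3R)-3-(hydroxymethyl)-2-methyloxiran-2-yl]propanal, via secondary ozonide 14 (not isolated)
Conditions: O3, CH2Cl2, −78 °C; Me2S, −78 °C to rt
Reagents that add atoms: ozone, [O-][O+]=O
Why: Criegee ozonolysis cleaves the only remaining alkene to the C1 aldehyde without touching the oxirane.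

Step 9
Reactants: 11 (1Z,2S,3Z)-1-bromo-4-iodo-1-(2-oxooxetan-3-ylidene)pent-3-en-2-yl (E)-2-methylbut-2-enoate; 15 3-[(2R,3R)-3-(hydroxymethyl)-2-methyloxiran-2-yl]propanal
Product: 17 (1Z,2S,3Z,5R)-1-bromo-5-hydroxy-7-[(2R,3R)-3-(hydroxymethyl)-2-methyloxiran-2-yl]-4-methyl-1-(2-oxooxetan-3-ylidene)hept-3-en-2-yl (E)-2-methylbut-2-enoate, via alkenylchromium 16 (not isolated)
Conditions: CrCl2 (4 equiv), (S)-N-[2-(4-isopropyl-4,5-dihydrooxazol-2-yl)-6-methylphenyl]methanesulfonamide (4.4 equiv), Et3N (4.4 equiv), NiCl2 (1 mol %), THF, 0 °C to rt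
Reagents that add atoms: none
Why: In this asymmetric Nozaki–Hiyama–Kishi coupling, zerovalent nickel at low loading inserts into the unhindered C–I bond far faster than into the tetrasubstituted C–Br bond, the alkenylchromium adds only to the aldehyde with retention of the Z-alkene, and the sulfonamide ligand on trivalent chromium sets C1 as R.

Step 10
Reactants: 17 the diol from step 9
Product: 18 (1Z,2S,3Z,5R)-1-bromo-7-[(2R,3S)-3-formyl-2-methyloxiran-2-yl]-5-hydroxy-4-methyl-1-(2-oxooxetan-3-ylidene)hept-3-en-2-yl (E)-2-methylbut-2-enoate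
Conditions: TEMPO (10 mol %), PhI(OAc)2 (1.1 equiv), CH2Cl2, rt
Reagents that add atoms: none
Why: Oxoammonium oxidation selects the unhindered primary alcohol over the secondary C1 carbinol and is neutral enough for the oxirane and the β-lactone (the C5 label changes to S by priority only).

Step 11
Reactants: 18 the seco-aldehyde from step 10
Product: 21 (1R,4R,5R,6S,8S,9Z)-4,5-epoxy-1,13-dihydroxy-8-tigloyloxygermacra-7(11),9-dien-12,6-olide (target), via alkenylchromium 19 (not isolated), via macrocyclic chromium alkoxide 20 (not isolated)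
Conditions: CrCl2 (15 equiv), NiCl2 (1.5 equiv), degassed DMSO–THF 3:1, syringe-pump addition of 18 over 12 h to 1 mM, rt to 40 °C; aqueous work-up
Reagents that add atoms: none
Why: Proposed new method: zerovalent nickel inserts into the carbonyl-activated C7–Br bond, transmetallation gives alkenyl–CrCl2 species 19 held by the cis lactone carbonyl, its Nozaki–Hiyama–Kishi attack on the epoxy aldehyde closes the ten-membered ring (20), and the C6 chromium alkoxide, locked cis to the strained oxetan-2-one carbonyl, transfers the acyl group at once to give the butenolide and free C13–OH, so both rings form in one operation; the closest known types are Ni/Cr closures of ten-membered rings, butenolide formation from cis-β-haloacrylates and aldehydes under CrCl2/NiCl2, and Barbier closures onto the same 4,5-epoxy aldehyde in germacranolide work, by analogy with which the 6S (threo) carbinol is expected from the folded conformer that keeps the oxirane and the Z-alkene on the ring periphery.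

## Compound list

1 | but-2-yn-1-ol | CC#CCO | starting material
2 | sodium 2,2-bis(2-methoxyethoxy)-3-methyl-2,5-dihydro-1,2-oxaaluminol-2-uide (cyclic alkenylalanate) | CC1=CCO[Al-]1(OCCOC)OCCOC.[Na+] | intermediate
3 | (Z)-3-iodobut-2-en-1-ol | C/C(I)=C/CO | intermediate
4 | (Z)-3-iodobut-2-enal | C/C(I)=C/C=O | intermediate
5 | tert-butyldimethyl(prop-2-yn-1-yloxy)silane | C#CCO[Si](C)(C)C(C)(C)C | starting material
6 | methyl{3-[(tert-butyldimethylsilyl)oxy]prop-1-yn-1-yl}zinc | C[Zn]C#CCO[Si](C)(C)C(C)(C)C | intermediate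
7 | (2Z,4S)-7-[(tert-butyldimethylsilyl)oxy]-2-iodohept-2-en-5-yn-4-ol | C/C(I)=C/[C@H](O)C#CCO[Si](C)(C)C(C)(C)C | intermediate
8 | (E)-2-methylbut-2-enoyl chloride (tigloyl chloride) | C/C=C(\C)C(=O)Cl | starting material
9 | (2Z,4S)-7-[(tert-butyldimethylsilyl)oxy]-2-iodohept-2-en-5-yn-4-yl (E)-2-methylbut-2-enoate | C/C=C(\C)C(=O)O[C@H](C#CCO[Si](C)(C)C(C)(C)C)/C=C(/C)I | intermediate
10 | (2Z,4S)-7-hydroxy-2-iodohept-2-en-5-yn-4-yl (E)-2-methylbut-2-enoate | C/C=C(\C)C(=O)O[C@H](C#CCO)/C=C(/C)I | intermediate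
11 | (1Z,2S,3Z)-1-bromo-4-iodo-1-(2-oxooxetan-3-ylidene)pent-3-en-2-yl (E)-2-methylbut-2-enoate (Br cis to the lactone C=O) | C/C=C(\C)C(=O)O[C@H](/C(Br)=C1\COC1=O)/C=C(/C)I | intermediate
12 | geraniol | CC(C)=CCC/C(C)=C/CO | starting material
13 | (2R,3R)-2,3-epoxygeraniol | CC(C)=CCC[C@@]1(C)O[C@@H]1CO | intermediate
14 | secondary ozonide of 13 (3,3-dimethyl-1,2,4-trioxolane, epimeric at the acetal carbon) | CC1(C)OOC(CC[C@@]2(C)O[C@@H]2CO)O1 | intermediate
15 | 3-[(2R,3R)-3-(hydroxymethyl)-2-methyloxiran-2-yl]propanal | O=CCC[C@@]1(C)O[C@@H]1CO | intermediate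
16 | C10 alkenyl(dichloro)chromium derived from 11 | C/C=C(\C)C(=O)O[C@H](/C(Br)=C1\COC1=O)/C=C(/C)[Cr](Cl)Cl | intermediate
17 | (1Z,2S,3Z,5R)-1-bromo-5-hydroxy-7-[(2R,3R)-3-(hydroxymethyl)-2-methyloxiran-2-yl]-4-methyl-1-(2-oxooxetan-3-ylidene)hept-3-en-2-yl (E)-2-methylbut-2-enoate | C/C=C(\C)C(=O)O[C@H](/C(Br)=C1\COC1=O)/C=C(/C)[C@H](O)CC[C@@]1(C)O[C@@H]1CO | intermediate
18 | (1Z,2S,3Z,5R)-1-bromo-7-[(2R,3S)-3-formyl-2-methyloxiran-2-yl]-5-hydroxy-4-methyl-1-(2-oxooxetan-3-ylidene)hept-3-en-2-yl (E)-2-methylbut-2-enoate | C/C=C(\C)C(=O)O[C@H](/C(Br)=C1\COC1=O)/C=C(/C)[C@H](O)CC[C@@]1(C)O[C@@H]1C=O | intermediate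
19 | C7 alkenyl(dichloro)chromium derived from 18 | C/C=C(\C)C(=O)O[C@H](/C([Cr](Cl)Cl)=C1\COC1=O)/C=C(/C)[C@H](O)CC[C@@]1(C)O[C@@H]1C=O | intermediate
20 | ten-membered carbocycle with C6–OCrCl2 and the 7(11)-ylidene oxetan-2-one still intact (C6 cis to C12) | C/C=C(\C)C(=O)O[C@H]1/C=C(/C)[C@H](O)CC[C@@]2(C)O[C@@H]2[C@@H](O[Cr](Cl)Cl)/C1=C3/COC3=O | intermediate
21 | (1R,4R,5R,6S,8S,9Z)-4,5-epoxy-1,13-dihydroxy-8-tigloyloxygermacra-7(11),9-dien-12,6-olide (CNP0167056.1) | C/C=C(\C)C(=O)O[C@H]1/C=C(/C)[C@H](O)CC[C@@]2(C)O[C@@H]2[C@H]2OC(=O)C(CO)=C12 | target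

## Step count

Total steps: 11. Longest linear sequence: 9 (steps 1–6, then 9–11).

## Three steps most likely to fail

**Step 11.**
- Possible failures:
  - loss of the β-placed tiglate from the C7–metal species to give an allene
  - protodebromination
  - attack of C1–OH on the oxirane under Lewis-acidic trivalent chromium
  - the wrong C6 epimer
- The fallback sets out from 11 and 12 and returns at 21. It makes the oxirane last.
- Chemoselective ozonolysis of the electron-rich 6,7-alkene of 12 gives (E)-6-hydroxy-4-methylhex-4-enal F8.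
- Coupling F8 with 11 under the step 9 conditions gives the allylic diol F9.
- TEMPO/PhI(OAc)2 gives the enal F10, which has no acid-sensitive hydroxy-epoxide.
- The same Ni/Cr closure with β-lactone opening gives the 4,5-alkene macrocycle F11.
- mCPBA (1 equiv, NaHCO3, CH2Cl2, 0 °C) should epoxidise the strained E-alkene from its outer face, syn to O6. The C9=C10 alkene is deactivated by two allylic oxygens. This gives 21.

**Step 9.**
- Possible failures: competing activation of the C7–Br bond, or weak ligand control at C1.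
- The fallback sets out from 11 and 15 and returns at 17. It replaces ligand control by an oxidation/reduction sequence.
- The coupling is run without ligand at minimal NiCl2 loading. It gives 17 together with its C1 epimer F6.
- MnO2 oxidises only the allylic carbinol of both epimers to the single Z-enone F7. The epoxy carbinol is not allylic and stays.
- (S)-Me-CBS oxazaborolidine with BH3·SMe2 at −40 °C reduces F7, with the alkenyl group acting as the large group, to the 1R alcohol 17.

**Step 6.**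
- Possible failures: transient zerovalent palladium inserting into the vinyl iodide, or poor regiocontrol next to the bulky C8.
- The fallback sets out from 7 and returns at 11. It carries C10 as a silane through the palladium step.
- TMSCl/imidazole gives the O-trimethylsilyl ether F1.
- t-BuLi (2 equiv, −78 °C) causes lithium–iodine exchange and a 1,4 O-to-C silyl shift (retro-Brook) to the Z-vinylsilane carbinol F2.
- Acylation with 8 gives the tiglate F3, and HF·pyridine gives the alkynol F4.
- PdBr2/CuBr2/CO gives the bromoalkylidene β-lactone F5.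
- N-iodosuccinimide in (CF3)2CHOH effects ipso-iododesilylation with retention to give 11.

## Further compounds

F1 | step 6 | (2Z,4S)-7-[(tert-butyldimethylsilyl)oxy]-2-iodo-4-[(trimethylsilyl)oxy]hept-2-en-5-yne | C/C(I)=C/[C@H](O[Si](C)(C)C)C#CCO[Si](C)(C)C(C)(C)C
F2 | step 6 | (2Z,4S)-7-[(tert-butyldimethylsilyl)oxy]-2-(trimethylsilyl)hept-2-en-5-yn-4-ol | C/C([Si](C)(C)C)=C/[C@H](O)C#CCO[Si](C)(C)C(C)(C)C
F3 | step 6 | (2Z,4S)-7-[(tert-butyldimethylsilyl)oxy]-2-(trimethylsilyl)hept-2-en-5-yn-4-yl (E)-2-methylbut-2-enoate | C/C=C(\C)C(=O)O[C@H](C#CCO[Si](C)(C)C(C)(C)C)/C=C(/C)[Si](C)(C)C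
F4 | step 6 | (2Z,4S)-7-hydroxy-2-(trimethylsilyl)hept-2-en-5-yn-4-yl (E)-2-methylbut-2-enoate | C/C=C(\C)C(=O)O[C@H](C#CCO)/C=C(/C)[Si](C)(C)C
F5 | step 6 | (1Z,2S,3Z)-1-bromo-1-(2-oxooxetan-3-ylidene)-4-(trimethylsilyl)pent-3-en-2-yl (E)-2-methylbut-2-enoate | C/C=C(\C)C(=O)O[C@H](/C(Br)=C1\COC1=O)/C=C(/C)[Si](C)(C)C
F6 | step 9 | C1 epimer (5S) of 17 | C/C=C(\C)C(=O)O[C@H](/C(Br)=C1\COC1=O)/C=C(/C)[C@@H](O)CC[C@@]1(C)O[C@@H]1CO
F7 | step 9 | C1 ketone (Z-enone) corresponding to 17 | C/C=C(\C)C(=O)O[C@H](/C(Br)=C1\COC1=O)/C=C(/C)C(=O)CC[C@@]1(C)O[C@@H]1CO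
F8 | step 11 | (E)-6-hydroxy-4-methylhex-4-enal | O=CCC/C(C)=C/CO
F9 | step 11 | 4,5-alkene analogue of 17 (1R,8S; 4E,9Z) | C/C=C(\C)C(=O)O[C@H](/C(Br)=C1\COC1=O)/C=C(/C)[C@H](O)CC/C(C)=C/CO
F10 | step 11 | 4,5-alkene analogue of 18 (C6 enal) | C/C=C(\C)C(=O)O[C@H](/C(Br)=C1\COC1=O)/C=C(/C)[C@H](O)CC/C(C)=C/C=O
F11 | step 11 | (1R,6R,8S,4E,9Z)-1,13-dihydroxy-8-tigloyloxygermacra-4,7(11),9-trien-12,6-olide (C6 arranged in space as in 21) | C/C=C(\C)C(=O)O[C@H]1/C=C(/C)[C@H](O)CC/C(C)=C/[C@H]2OC(=O)C(CO)=C12
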